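**Plan**

- Retrosynthesis: the C1 carbinol goes back to the 4-aryl-1-tetralone. Ring B (C1, C2, C3, C4, C4a, C8a) is then cut at C1–C2 and C3–C4 in a retro-Diels–Alder sense. This leaves a two-carbon acrylate (C2–C3, its ester a traceless activator on C2) and the ortho-quinodimethane C1=C8a–C4a=C4.
- Enabling feature: ring B is fused to aromatic ring A along C4a–C8a, with a donor oxygen on C1 and the naphthyl group on C4. Its diene half can therefore be stored as the C1–C4-bonded valence isomer, a trans-2-aryl-3-methoxybenzocyclobutenol. This thermal source avoids triplet quenching by the naphthalene, which would undermine a photoenol route.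
- The four-membered ring is cut at C4–C4a (aryl carbanion plus epoxide). The epoxide is cut at C1–C4 into a benzylic sulfonium ylide (C1) and a 2-naphthaldehyde (C4).
- Forward: the purchased naphthalene is formylated at C2' and joined to the ring A fragment as a trans epoxide. The four-membered ring is closed, then opened, and ring B is closed in one operation. Ester removal, ketone reduction and acetal cleavage finish the route.
- Stereochemistry: C4 (R) comes from face selection on the planar dienolate by a titanium TADDOLate bound to the C1 oxygen. C1 (S, trans) comes from a reagent-controlled CBS reduction, which also diverts any 4S ketone into a separable cis diastereomer.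

Key step: step 8

Remark: locants C1–C8a are those of the tetralin of the target and are used for the same atoms throughout; primed locants belong to the naphthalene. TADDOL is trans-2,2-dimethyl-α,α,α',α'-tetraphenyl-1,3-dioxolane-4,5-dimethanol.

Assumption: no close analogue fixes the sense of induction of the TADDOLate in step 8. The route is written for the TADDOL enantiomer that favours 4R; both enantiomers are equally available.

**Route**

Step 1
Reactants: 1 naphthalene-1,8-diol
Product: 2 8-methoxynaphthalen-1-ol
Conditions: MeI (1.05 equiv), K2CO3, acetone, reflux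
Reagents that add atoms: iodomethane, CI
Why: Williamson etherification should stop at the monoether because the remaining peri hydroxyl is held in a strong hydrogen bond to the new methoxy oxygen, which lowers its acidity and nucleophilicity.

Step 2
Reactants: 2 8-methoxynaphthalen-1-ol
Product: 3 1-methoxy-8-(methoxymethoxy)naphthalene
Conditions: NaH, MOMCl, DMF, 0 °C to rt
Reagents that add atoms: chloromethyl methyl ether, COCCl
Why: Irreversible deprotonation breaks the peri hydrogen bond and Williamson-type O-alkylation installs an acetal that tolerates organolithiums and directs the next metalation.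

Step 3
Reactants: 3 1-methoxy-8-(methoxymethoxy)naphthalene
Product: 5 8-methoxy-1-(methoxymethoxy)naphthalene-2-carbaldehyde, via 2-naphthyllithium 4 (not isolated)
Conditions: n-BuLi (1.2 equiv), TMEDA (1.2 equiv), Et2O, 0 °C to rt; DMF, −78 °C to rt; H2O
Reagents that add atoms: N,N-dimethylformamide, CN(C)C=O
Why: Directed ortho-metalation: the chelating OMOM group outranks OMe as director and its peri position is blocked, so lithiation should occur at C2' and the DMF quench (Bouveault-type formylation) gives the aldehyde.

Step 4
Reactants: 6 2-bromo-3-methoxybenzaldehyde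
Product: 7 (2-bromo-3-methoxyphenyl)methanol
Conditions: NaBH4, MeOH, 0 °C
Reagents that add atoms: none
Why: Borohydride reduction of an aromatic aldehyde leaves the aryl bromide and the ether untouched.

Step 5
Reactants: 7 (2-bromo-3-methoxyphenyl)methanol
Product: 8 2-bromo-1-(bromomethyl)-3-methoxybenzene
Conditions: PBr3 (0.4 equiv), CH2Cl2, 0 °C
Reagents that add atoms: phosphorus tribromide, BrP(Br)Br
Why: This is the standard SN2 bromination of a primary benzylic alcohol through its phosphite ester, and no acid-labile group is present.

Step 6
Reactants: 8 2-bromo-1-(bromomethyl)-3-methoxybenzene; 5 8-methoxy-1-(methoxymethoxy)naphthalene-2-carbaldehyde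
Product: 11 rac-trans-2-(2-bromo-3-methoxyphenyl)-3-[8-methoxy-1-(methoxymethoxy)naphthalen-2-yl]oxirane, via thiolanium bromide 9 (not isolated), via sulfonium benzylide 10 (not isolated)
Conditions: tetrahydrothiophene (1.5 equiv), NaOH (2 equiv), t-BuOH–H2O 9:1, rt; chromatography on Et3N-deactivated silica
Reagents that add atoms: none
Why: One-flask Johnson–Corey–Chaykovsky epoxidation with a semistabilised benzylic ylide forms the C1–C4 bond; reversible formation of the syn betaine should channel the reaction to the trans epoxide, which fixes the relative configuration of both new centres (racemic), and the basic medium spares this acid-labile epoxide.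

Step 7
Reactants: 11 rac-trans-2-(2-bromo-3-methoxyphenyl)-3-[8-methoxy-1-(methoxymethoxy)naphthalen-2-yl]oxirane
Product: 14 rac-trans-3-methoxy-2-[8-methoxy-1-(methoxymethoxy)naphthalen-2-yl]benzocyclobuten-1-ol, via aryllithium epoxide 12 (not isolated), via bromomagnesium cyclobutenoxide 13 (not isolated)
Conditions: n-BuLi (1.05 equiv), THF, −78 °C; MgBr2·OEt2 (1.5 equiv), −78 to −20 °C; H2O at −20 °C
Reagents that add atoms: none
Why: Parham-type anionic cyclisation, known for ortho-bromostyrene and ortho-bromostilbene oxides: fast Br–Li exchange is followed by MgBr2-assisted attack of the aryl carbanion on the distal, naphthyl-activated epoxide carbon (the breaking C–O bond is exocyclic to the new four-membered ring, the epoxide C–C bond becomes part of it), with inversion at C4 and retention at C1, so the trans epoxide should give the trans alcohol.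

Step 8
Reactants: 14 rac-trans-3-methoxy-2-[8-methoxy-1-(methoxymethoxy)naphthalen-2-yl]benzocyclobuten-1-ol; 15 allyl acrylate
Product: 18 allyl (1R,4R)-1-hydroxy-5-methoxy-4-[8-methoxy-1-(methoxymethoxy)naphthalen-2-yl]-1,2,3,4-tetrahydronaphthalene-2-carboxylate (C2 epimers), via titanium bis(cyclobutenoxide) 16 (not isolated), via titanium-bound out-out oxy-ortho-quinodimethane 17 (not isolated)
Conditions: Ti(OiPr)4 (0.5 equiv), the appropriate enantiomer of TADDOL (0.55 equiv), toluene, rt; 14 (1.0 equiv), i-PrOH stripped with toluene under reduced pressure at ≤ 20 °C (all four isopropoxides displaced); 15 (5 equiv), 4 Å MS, BHT (cat.), toluene, 40–60 °C; aq. NaHCO3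
Reagents that add atoms: none
Why: Proposed new method: alcoholysis of Ti(TADDOLate)(OiPr)2 by 14 gives the cyclobutenoxide 16, whose metal-bound donor oxygen lowers the barrier of the strain-releasing conrotatory 4π opening; because 14 is trans, oxygen and naphthyl can both rotate outward and a single planar out,out dienolate 17 should result. The acrylate carbonyl is expected to bind to the same tetravalent titanium centre, and ring B closes by a suprafacial, concerted but asynchronous [4+2] cycloaddition (six-membered ring, C3–C4 leading, C1–C2 following) that restores the aromaticity of ring A. The closest known reaction types are the thermal or alkoxide-accelerated opening of benzocyclobutenols, trans-2-aryl ones included, with Diels–Alder trapping (racemic), and the Ti(OiPr)4/TADDOL-controlled Diels–Alder reaction of photochemically generated hydroxy-ortho-quinodimethanes; joining the thermal source to the chiral titanium template is what has not been shown. Regioselectivity follows from the oxygen donor on C1, which makes C4 the nucleophilic terminus, so C4 bonds to the acrylate β-carbon and the ester ends on C2 next to the carbinol. C4 is set by the face of 17 that the C2-symmetric TADDOLate leaves open to the bound acrylate, C1 is locked cis to C4 by the out,out geometry and the suprafacial addition, and C2 (endo or exo) is left uncontrolled because C1 and C2 lose their configuration in steps 9 and 10. The only selectivity that must be won is therefore enantiofacial, and the substrate helps by offering one diene geometry (the cis alcohol would open to the in,out diene and give the opposite C4 configuration for the same approach) and one covalent anchor, the C1 oxygen, for the chiral metal.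

Step 9
Reactants: 18 allyl (1R,4R)-1-hydroxy-5-methoxy-4-[8-methoxy-1-(methoxymethoxy)naphthalen-2-yl]-1,2,3,4-tetrahydronaphthalene-2-carboxylate
Product: 19 allyl (4R)-5-methoxy-4-[8-methoxy-1-(methoxymethoxy)naphthalen-2-yl]-1-oxo-1,2,3,4-tetrahydronaphthalene-2-carboxylate
Conditions: Dess–Martin periodinane (1.3 equiv), CH2Cl2, 0 °C to rt
Reagents that add atoms: none
Why: Dess–Martin oxidation of the secondary benzylic alcohol under nearly neutral conditions gives the enolisable β-keto ester, which removes the C1 centre and makes C2 irrelevant while C4, the MOM acetal and the allyl group are not touched.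

Step 10
Reactants: 19 allyl (4R)-5-methoxy-4-[8-methoxy-1-(methoxymethoxy)naphthalen-2-yl]-1-oxo-1,2,3,4-tetrahydronaphthalene-2-carboxylate
Product: 20 (4R)-5-methoxy-4-[8-methoxy-1-(methoxymethoxy)naphthalen-2-yl]-3,4-dihydronaphthalen-1(2H)-one
Conditions: Pd(OAc)2 (3 mol %), PPh3 (12 mol %), HCO2H (2 equiv), Et3N (2.5 equiv), THF, rt
Reagents that add atoms: none
Why: Tsuji-type deallylation–decarboxylation: zerovalent palladium ionises the allyl ester, the β-keto carboxylate loses CO2 and formate reduces the π-allyl unit to propene, all at room temperature and without strong base or heat, so the doubly benzylic C4–H of the tetralone should not epimerise (the reason for choosing the allyl ester).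

Step 11
Reactants: 20 (4R)-5-methoxy-4-[8-methoxy-1-(methoxymethoxy)naphthalen-2-yl]-3,4-dihydronaphthalen-1(2H)-one
Product: 21 (1S,4R)-5-methoxy-4-[8-methoxy-1-(methoxymethoxy)naphthalen-2-yl]-1,2,3,4-tetrahydronaphthalen-1-ol
Conditions: (R)-Me-CBS [(3aR)-1-methyl-3,3-diphenyltetrahydro-1H,3H-pyrrolo[1,2-c][1,3,2]oxazaborole] (15 mol %), BH3·SMe2 (1.0 equiv), THF, −20 °C; MeOH
Reagents that add atoms: none
Why: The Corey–Bakshi–Shibata reduction is reagent-controlled for 1-tetralones, 4-aryl-1-tetralones included, so the (R)-catalyst should deliver hydride to the Re face of C1 and give the 1S alcohol trans to the C4 aryl group, while any 4S ketone would end as the separable cis diastereomer and thereby raise the enantiomeric purity of 21.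

Step 12
Reactants: 21 (1S,4R)-5-methoxy-4-[8-methoxy-1-(methoxymethoxy)naphthalen-2-yl]-1,2,3,4-tetrahydronaphthalen-1-ol
Product: 23 (1S,4R)-4-(1-hydroxy-8-methoxynaphthalen-2-yl)-5-methoxy-1,2,3,4-tetrahydronaphthalen-1-ol, via bis(trimethylsilyl) ether 22 (not isolated)
Conditions: TMSOTf (4 equiv), 2,2'-bipyridyl (6 equiv), MeCN, 0 °C to rt; then H2O, rt
Reagents that add atoms: none
Why: Silyl triflate/2,2'-bipyridyl cleavage of an aromatic MOM ether turns the acetal into the aryl silyl ether in a weakly basic medium (the C1 hydroxyl is silylated in passing), and water then hydrolyses both silyl ethers, so the ionisable benzylic C1–O bond never meets a strong protic acid and neither stereocentre is disturbed.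

**Compound list**

1 | naphthalene-1,8-diol | Oc1cccc2cccc(O)c12 | starting material
2 | 8-methoxynaphthalen-1-ol | COc1cccc2cccc(O)c12 | intermediate
3 | 1-methoxy-8-(methoxymethoxy)naphthalene | COCOc1cccc2cccc(OC)c12 | intermediate
4 | [8-methoxy-1-(methoxymethoxy)naphthalen-2-yl]lithium | [Li]c1ccc2cccc(OC)c2c1OCOC | intermediate
5 | 8-methoxy-1-(methoxymethoxy)naphthalene-2-carbaldehyde | COCOc1c(C=O)ccc2cccc(OC)c12 | intermediate
6 | 2-bromo-3-methoxybenzaldehyde | COc1cccc(C=O)c1Br | starting material
7 | (2-bromo-3-methoxyphenyl)methanol | COc1cccc(CO)c1Br | intermediate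
8 | 2-bromo-1-(bromomethyl)-3-methoxybenzene | COc1cccc(CBr)c1Br | intermediate
9 | 1-[(2-bromo-3-methoxyphenyl)methyl]thiolan-1-ium bromide | COc1cccc(C[S+]2CCCC2)c1Br.[Br-] | intermediate
10 | (2-bromo-3-methoxyphenyl)(thiolan-1-ium-1-yl)methanide | COc1cccc([CH-][S+]2CCCC2)c1Br | intermediate
11 | trans-2-(2-bromo-3-methoxyphenyl)-3-[8-methoxy-1-(methoxymethoxy)naphthalen-2-yl]oxirane, racemic, (2R,3R) enantiomer drawn | COc1cccc([C@@H]2[C@H](O2)c3ccc4cccc(OC)c4c3OCOC)c1Br | intermediate
12 | aryllithium from 11 (lithium in place of bromine), racemic | COc1cccc([C@@H]2[C@H](O2)c3ccc4cccc(OC)c4c3OCOC)c1[Li] | intermediate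
13 | bromomagnesium alkoxide of 14, racemic | COc1cccc2c1[C@@H](c1ccc3cccc(OC)c3c1OCOC)[C@@H]2O[Mg]Br | intermediate
14 | trans-3-methoxy-2-[8-methoxy-1-(methoxymethoxy)naphthalen-2-yl]benzocyclobuten-1-ol, racemic, (1S,2R) enantiomer drawn | COc1cccc2c1[C@@H](c1ccc3cccc(OC)c3c1OCOC)[C@@H]2O | intermediate
15 | allyl acrylate (prop-2-en-1-yl prop-2-enoate) | C=CC(=O)OCC=C | starting material
16 | Ti(TADDOLate)(OR)2, R = cyclobutenyl residue of 14 (trans, both enantiomers; stereocentres of R not drawn); configuration of the single TADDOLate enantiomer not encoded in the SMILES | CC1(C)OC2C(O1)C(c1ccccc1)(c1ccccc1)O[Ti](OC1c3cccc(OC)c3C1c1ccc3cccc(OC)c3c1OCOC)(OC1c3cccc(OC)c3C1c1ccc3cccc(OC)c3c1OCOC)OC2(c1ccccc1)c1ccccc1 | intermediate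
17 | out,out oxy-ortho-quinodimethane C1=C8a–C4a=C4, oxygen bound to Ti(TADDOLate) in the flask (SMILES of the protonated dienol ligand) | COC1=CC=C/C(=C\O)/C1=C/c1ccc2cccc(OC)c2c1OCOC | intermediate
18 | allyl (1R,4R)-1-hydroxy-5-methoxy-4-[8-methoxy-1-(methoxymethoxy)naphthalen-2-yl]-1,2,3,4-tetrahydronaphthalene-2-carboxylate, 1,4-cis, C2 epimers | COc1cccc2c1[C@@H](c1ccc3cccc(OC)c3c1OCOC)CC(C(=O)OCC=C)[C@H]2O | intermediate
19 | allyl (4R)-5-methoxy-4-[8-methoxy-1-(methoxymethoxy)naphthalen-2-yl]-1-oxo-1,2,3,4-tetrahydronaphthalene-2-carboxylate (keto/enol, C2 undefined) | COc1cccc2c1[C@@H](c1ccc3cccc(OC)c3c1OCOC)CC(C(=O)OCC=C)C2=O | intermediate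
20 | (4R)-5-methoxy-4-[8-methoxy-1-(methoxymethoxy)naphthalen-2-yl]-3,4-dihydronaphthalen-1(2H)-one | COc1cccc2c1[C@@H](c1ccc3cccc(OC)c3c1OCOC)CCC2=O | intermediate
21 | (1S,4R)-5-methoxy-4-[8-methoxy-1-(methoxymethoxy)naphthalen-2-yl]-1,2,3,4-tetrahydronaphthalen-1-ol (trans) | COc1cccc2c1[C@@H](c1ccc3cccc(OC)c3c1OCOC)CC[C@@H]2O | intermediate
22 | bis(trimethylsilyl) ether of 23 | COc1cccc2c1[C@@H](c1ccc3cccc(OC)c3c1O[Si](C)(C)C)CC[C@@H]2O[Si](C)(C)C | intermediate
23 | (1S,4R)-4-(1-hydroxy-8-methoxynaphthalen-2-yl)-5-methoxy-1,2,3,4-tetrahydronaphthalen-1-ol | COc1cccc2c1[C@@H](c1ccc3cccc(OC)c3c1O)CC[C@@H]2O | target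

**Step count**

- Total steps: 12.
- Longest linear sequence: 10 steps, from 1 through steps 1–3 and 6–12. The branch from 6 counts 9.

**Steps most likely to fail**

**Step 8.** Three processes may interfere:
- A titanium centre carrying four alkoxide ligands binds the acrylate only weakly, so unbound acrylate may add to either face and facial selectivity may be poor.
- Proton transfer to C4 of the dienolate (tautomerisation to the arylmethylbenzaldehyde) may outrun the cycloaddition.
- β-Elimination of the C1 oxygen from the adduct may occur.

The fallback uses known chemistry, sets out from 14 and 15 and comes back at 21. Heating 14 with 15 in toluene at 80–110 °C without any metal is the established racemic version and should give the racemic 1,4-cis adduct F1. Dess–Martin oxidation then leads to the racemic β-keto ester F2, and the Pd(OAc)2/PPh3/formate decarboxylation to the racemic tetralone F3. Reduction of F3 with the same (R)-Me-CBS/BH3·SMe2 system is a stereodivergent reaction on a racemate, known for 4-aryl-1-tetralones. Both enantiomers are reduced to 1S alcohols: the 4R ketone gives 21 and the 4S ketone gives the (1S,4S)-cis alcohol F4. The two diastereomers are separated by chromatography. The price is that no more than half of the material can reach 21.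

**Step 7.** Two kinds of loss are possible:
- Before the strained ring closes, the Lewis-acid-activated, very electron-rich epoxide may rearrange, or the aryl-metal may capture a proton.
- After closure, the metal alkoxide may open prematurely and tautomerise to the aldehyde during protic work-up and chromatography.

The fallback answers only the second loss. It sets out from 11 and comes back at 18, and the free alcohol is never released. The cold solution of 13 is diluted with toluene and freed of most THF. It is then treated with TiCl2(TADDOLate) (0.5 equiv, from TiCl2(OiPr)2 and TADDOL of the appropriate handedness, with i-PrOH stripped), so that salt metathesis gives 16 directly. Compound 15 is added and the mixture is warmed as in step 8. Ring closure, transfer to the chiral metal, opening and cycloaddition thus become one relay instead of an isolation followed by alcoholysis.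

**Step 12.** The benzylic C1–O bond may ionise, leading to epimerisation, elimination to the dihydronaphthalene or capture by the neighbouring naphthol oxygen. Cleavage of the hindered acetal may also be incomplete.

The fallback sets out from 20 and comes back at 23 by reversing the order of the last two operations. The acetal is removed at the ketone stage, where no benzylic alcohol is present, with HCl (cat.) in MeOH at 40 °C to give the free naphthol ketone F5. F5 is then reduced by Noyori asymmetric transfer hydrogenation with RuCl[(S,S)-TsDPEN](p-cymene) in HCO2H–Et3N 5:2 at rt. This method tolerates free phenols and should give the 1S alcohol, which is 23.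

**Further compounds**

F1 | step 8 | racemic allyl 1,4-cis-1-hydroxy-5-methoxy-4-[8-methoxy-1-(methoxymethoxy)naphthalen-2-yl]-1,2,3,4-tetrahydronaphthalene-2-carboxylate | COc1cccc2c1C(c1ccc3cccc(OC)c3c1OCOC)CC(C(=O)OCC=C)C2O
F2 | step 8 | racemic allyl 5-methoxy-4-[8-methoxy-1-(methoxymethoxy)naphthalen-2-yl]-1-oxo-1,2,3,4-tetrahydronaphthalene-2-carboxylate | COc1cccc2c1C(c1ccc3cccc(OC)c3c1OCOC)CC(C(=O)OCC=C)C2=O
F3 | step 8 | racemic 5-methoxy-4-[8-methoxy-1-(methoxymethoxy)naphthalen-2-yl]-3,4-dihydronaphthalen-1(2H)-one | COc1cccc2c1C(c1ccc3cccc(OC)c3c1OCOC)CCC2=O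
F4 | step 8 | (1S,4S)-5-methoxy-4-[8-methoxy-1-(methoxymethoxy)naphthalen-2-yl]-1,2,3,4-tetrahydronaphthalen-1-ol (cis) | COc1cccc2c1[C@H](c1ccc3cccc(OC)c3c1OCOC)CC[C@@H]2O
F0 | step 7 | none | none
F5 | step 12 | (4R)-4-(1-hydroxy-8-methoxynaphthalen-2-yl)-5-methoxy-3,4-dihydronaphthalen-1(2H)-one | COc1cccc2c1[C@@H](c1ccc3cccc(OC)c3c1O)CCC2=O
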